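A leftover of 2.4% starting complex still stands in the south run at 60.0 h, beside 2.1% of complex with three exchanged, which had read 14.4% at 10.0 h. That complex is an intermediate, made with incoming ligand and later lost, so the quick number wanted for the flask is how high it climbs, and when.

| flask | starting complex | incoming ligand | remark | time |
|---|---|---|---|---|
| south | 20 mM | 1.2 equiv | run made earlier |  |
| west | 20 mM | 1.9 equiv | run made earlier |  |
| east | 40 mM | 2.5 equiv | run made earlier |  |
| flask | 20 mM | 2.50 equiv |  | 50 h |

| run | time / h | complex with three exchanged / % | starting complex / % |
|---|---|---|---|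
| south | 2.00 | 3.2 | 36.9 |
| south | 5.00 | 12.8 | 16.1 |
| south | 10.0 | 14.4 | 7.2 |
| south | 25.0 | 5.9 | 3.2 |
| south | 60.0 | 2.1 | 2.4 |
| west | 2.00 | 12.0 | 25.0 |
| west | 5.00 | 26.1 | 6.8 |
| west | 10.0 | 27.7 | 3.2 |
| west | 25.0 | 14.6 | 3.2 |
| west | 60.0 | 5.3 | 3.1 |
| east | 2.00 | 39.0 | 9.2 |
| east | 5.00 | 50.2 | 3.4 |
| east | 10.0 | 43.6 | 1.3 |
| east | 25.0 | 20.5 | 1.6 |
| east | 60.0 | 6.5 | 1.2 |

(scatter of a reading: 1 percentage point)



* time, not beyond 50 h, at which the flask holds most complex with three exchanged
* the amount of complex with three exchanged, in percent of the starting complex charged, at that time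
* earliest time at which at least nineteen twentieths of that best amount are there
* latest time at which they still are

Each complex with three exchanged has taken up 3 incoming ligands, so at 2.50 equiv the incoming ligand is the limiting reagent and the flask has a ceiling of 83.3%. Divide the fall of starting complex over the first 2.00 h by the late fall of complex with three exchanged, and the hours drop out: build over loss reads 16.9 in south and 36.4 in east, about twice as much.

The highest reading over a run's own ceiling, the ceiling share, climbs with it: 36.0% in south at 24.0 mM of ligand charged, 60.2% in east at 100 mM. The rise of that share per natural-logarithm step of ligand molarity, the molarity gain, reads 0.170 between these two runs. The west run, kept out of that line, is reckoned at 43.8% and reads 43.7%. For the flask, at 50.0 mM, this reckoning gives a height of 40.4% and no times.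

The forecast that came with the request says 42% at 7.5 h, with the window from 5.2 h to 11 h, on the ground that “Formation should therefore be about 1.5 times slower than east”. Its height stands 1.6 percentage points above the reckoning here.

The flask gives 42.7% at 7.65 h, with the window from 5.37 h to 10.8 h, so the forecast holds.

    complex with three exchanged ⇌ isomer of the product (K = 18.2, k = 1.89 × 10⁻⁵ /s)
    crystals ⇌ leaving ligand, rate k2*(cs2 - [leaving ligand]) while solid is left; crystals form when [leaving ligand] > cs2 (solubility = 3.00 mM, k = 5.97 × 10⁻⁴ /s)
    complex with one exchanged + incoming ligand → leaving ligand + complex with two exchanged (k = 0.00833 /M/s)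
    starting complex + incoming ligand → leaving ligand + complex with one exchanged (k = 0.00518 /M/s)
    starting complex ⇌ dormant form (K = 11.5, k = 5.18 × 10⁻⁵ /s)
    complex with two exchanged + incoming ligand → leaving ligand + complex with three exchanged (k = 0.00652 /M/s)

The flask's ceiling share comes to 51.3%. The forecast's numbers stop fitting at twice the dilution, where the highest amount is 32.9%, at 11.2 h. The neighbouring flask with 5.0 mM of starting complex holds the same equivalents at 12.5 mM of ligand, and the molarity gain puts its height at 20.8%. That flask reaches 22.6%.

The runs are calculated on assumed constants, noise included.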